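The synthesis rests on disconnecting the C2–C3 bond of the pyranone ring (ring C). C2 is benzylic, bound to O1 and to catechol ring B; in an open precursor it is the CH2 of an aryl benzyl ether, whose C–H bonds are the most hydridic in the molecule. A rhodium carbene held at C3 by the C4 carbonyl on ring A inserts into one of them, so a single operation closes ring C, forms C2–C3 and sets C2 under catalyst control. The precursor is a 2-(3,4-disilyloxybenzyloxy)aryl diazomethyl ketone already carrying the 7-O-prenyl group; the C3 hydroxyl is then added trans by enolate oxidation.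

Key step: step 7

Assumption: the enantiomer of Rh2(BSP)4 (BSP = N-benzenesulfonylprolinate) that delivers the 2S flavanone 12 is fixed in a first screen.

Step 1
Reactants: 1 1-(2,4,6-trihydroxyphenyl)ethanone; 2 1-bromo-3-methylbut-2-ene (prenyl bromide)
Product: 3 1-[2,6-dihydroxy-4-(3-methylbut-2-enyloxy)phenyl]ethanone
Conditions: K2CO3 (1 equiv), acetone, reflux
Reagents that add atoms: none
Why: Williamson ether synthesis, in which the 4-hydroxyl (para to the acetyl group and not tied up in the hydrogen bond to the carbonyl) is the most acidic and most accessible phenol, so one equivalent of the allylic bromide should alkylate it selectively by SN2.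

Step 2
Reactants: 4 3,4-dihydroxybenzaldehyde
Product: 5 3,4-bis(tert-butyldimethylsilyloxy)benzaldehyde
Conditions: TBSCl, imidazole, DMF, 0 °C to rt
Reagents that add atoms: tert-butyldimethylsilyl chloride CC(C)(C)[Si](C)(C)Cl
Why: Imidazole-promoted silyl ether formation should cap both catechol hydroxyls with groups that tolerate the later amide bases and the carbene step and leave with fluoride at the end.

Step 3
Reactants: 5 3,4-bis(tert-butyldimethylsilyloxy)benzaldehyde
Product: 6 [3,4-bis(tert-butyldimethylsilyloxy)phenyl]methanol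
Conditions: NaBH4, EtOH/THF, 0 °C
Reagents that add atoms: none
Why: Borohydride reduction of the aryl aldehyde should give the primary benzylic alcohol, the aryl silyl ethers surviving short exposure at 0 °C.

Step 4
Reactants: 3 1-[2,6-dihydroxy-4-(3-methylbut-2-enyloxy)phenyl]ethanone; 6 [3,4-bis(tert-butyldimethylsilyloxy)phenyl]methanol
Product: 7 1-[2-{[3,4-bis(tert-butyldimethylsilyloxy)phenyl]methoxy}-6-hydroxy-4-(3-methylbut-2-enyloxy)phenyl]ethanone
Conditions: PPh3, DIAD, THF, 0 °C to rt (3 in slight excess)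
Reagents that add atoms: none
Why: Mitsunobu etherification under neutral conditions, in which one of the two equivalent ortho-phenols displaces the oxyphosphonium of the primary benzylic alcohol, and the remaining hydroxyl, now chelated to the carbonyl and flanked by the new ether, should resist a second alkylation.

Step 5
Reactants: 7 1-[2-{[3,4-bis(tert-butyldimethylsilyloxy)phenyl]methoxy}-6-hydroxy-4-(3-methylbut-2-enyloxy)phenyl]ethanone
Product: 8 1-[2-{[3,4-bis(tert-butyldimethylsilyloxy)phenyl]methoxy}-4-(3-methylbut-2-enyloxy)-6-(triisopropylsilyloxy)phenyl]ethanone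
Conditions: TIPSOTf, 2,6-lutidine, CH2Cl2, 0 °C
Reagents that add atoms: triisopropylsilyl trifluoromethanesulfonate CC(C)[Si](OS(=O)(=O)C(F)(F)F)(C(C)C)C(C)C
Why: Silyl triflate silylation should cap the chelated phenol, the bulky triisopropylsilyl group being chosen because it resists oxygen-to-oxygen migration to the enolates of steps 6 and 8 and shields this oxygen from the carbene of step 7.

Step 6
Reactants: 8 1-[2-{[3,4-bis(tert-butyldimethylsilyloxy)phenyl]methoxy}-4-(3-methylbut-2-enyloxy)-6-(triisopropylsilyloxy)phenyl]ethanone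
Product: 11 2-diazo-1-[2-{[3,4-bis(tert-butyldimethylsilyloxy)phenyl]methoxy}-4-(3-methylbut-2-enyloxy)-6-(triisopropylsilyloxy)phenyl]ethanone, via lithium enolate 9 (not isolated), via trifluoroacetyl diketone 10 (not isolated)
Conditions: LiN(SiMe3)2, THF, −78 °C; CF3CO2CH2CF3; dilute aq. HCl wash; then MsN3, Et3N, H2O (1 equiv), MeCN, rt
Reagents that add atoms: methanesulfonyl azide CS(=O)(=O)N=[N+]=[N-]; 2,2,2-trifluoroethyl trifluoroacetate O=C(OCC(F)(F)F)C(F)(F)F (its trifluoroacetyl group is carried only by intermediate 10)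
Why: Detrifluoroacetylative Regitz-type diazo transfer, in which Claisen trifluoroacetylation of the kinetic lithium enolate activates the methyl group, the sulfonyl azide delivers N2 to the 1,3-dicarbonyl carbon and the trifluoroacetyl group leaves as the N-acyl sulfonamide.

Step 7
Reactants: 11 2-diazo-1-[2-{[3,4-bis(tert-butyldimethylsilyloxy)phenyl]methoxy}-4-(3-methylbut-2-enyloxy)-6-(triisopropylsilyloxy)phenyl]ethanone
Product: 12 (2S)-2-[3,4-bis(tert-butyldimethylsilyloxy)phenyl]-7-(3-methylbut-2-enyloxy)-5-(triisopropylsilyloxy)chroman-4-one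
Conditions: Rh2(BSP)4 (1 mol %, enantiomer chosen for the 2S configuration of 12), CH2Cl2, 40 °C, slow addition of 11 at high dilution
Reagents that add atoms: none
Why: Rh2(BSP)4 extrudes N2 from 11 to give an electrophilic catalyst-bound carbene at the future C3, which takes up a C–H bond of the benzyloxy CH2 through a three-centre, hydride-transfer-like transition state in which C2–C3 forms as the hydrogen moves to C3 (intramolecular carbene C–H insertion). The closest known reaction type is the enantioselective cyclisation of ortho-alkoxyaryl α-diazoketones to chroman-4-ones under chiral divalent-rhodium carboxylates. Ring C (O1, C2, C3, C4, C4a, C8a) closes by 1,6-insertion, a five-membered alternative being impossible because the 1,5-position is O1 itself. The single new stereocenter, C2, is set by the chiral prolinate ligands, which distinguish the two enantiotopic benzylic hydrogens and should give the 2S flavanone. The step needs C–H insertion to beat oxonium-ylide formation at O1 or at the silylated 5-oxygen and any reaction at the prenyl alkene: O1 is a weakly nucleophilic aryl oxygen conjugated to the C4 carbonyl, the 5-oxygen is buried under the triisopropylsilyl group, the target C–H is activated by O1 and by electron-rich ring B, and slow addition at high dilution suppresses intermolecular cyclopropanation.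

Step 8
Reactants: 12 (2S)-2-[3,4-bis(tert-butyldimethylsilyloxy)phenyl]-7-(3-methylbut-2-enyloxy)-5-(triisopropylsilyloxy)chroman-4-one
Product: 14 (2R,3R)-2-[3,4-bis(tert-butyldimethylsilyloxy)phenyl]-3-hydroxy-7-(3-methylbut-2-enyloxy)-5-(triisopropylsilyloxy)chroman-4-one, via sodium enolate 13 (not isolated)
Conditions: NaN(SiMe3)2, THF, −78 °C; then 3-phenyl-2-(phenylsulfonyl)oxaziridine, −78 °C; aq. NH4Cl
Reagents that add atoms: 3-phenyl-2-(phenylsulfonyl)oxaziridine O=S(=O)(c1ccccc1)N1OC1c1ccccc1
Why: Davis oxidation, in which the kinetically formed sodium enolate (cold enough that β-elimination of the O1 phenoxide should not compete) takes oxygen at C3 from the face opposite the C2 aryl group, setting the 2,3-trans relationship by substrate control without touching the prenyl alkene; C2 keeps its spatial arrangement and its descriptor changes from S to R only because C3 now outranks the aryl group.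

Step 9
Reactants: 14 (2R,3R)-2-[3,4-bis(tert-butyldimethylsilyloxy)phenyl]-3-hydroxy-7-(3-methylbut-2-enyloxy)-5-(triisopropylsilyloxy)chroman-4-one
Product: 15 (2R,3R)-2-(3,4-dihydroxyphenyl)-3,5-dihydroxy-7-(3-methylbut-2-enyloxy)chroman-4-one
Conditions: Bu4NF, AcOH (1:1), THF, 0 °C to rt
Reagents that add atoms: none
Why: Fluoride-mediated cleavage of the three aryl silyl ethers, with acetic acid buffering so that the liberated phenols stay protonated and neither base-induced opening of ring C (epimerisation at C2 and C3) nor loss of the prenyl ether should occur.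

Compound list
1 | 1-(2,4,6-trihydroxyphenyl)ethanone | CC(=O)c1c(O)cc(O)cc1O | starting material
2 | 1-bromo-3-methylbut-2-ene | CC(C)=CCBr | starting material
3 | 1-[2,6-dihydroxy-4-(3-methylbut-2-enyloxy)phenyl]ethanone | CC(C)=CCOc1cc(O)c(C(C)=O)c(O)c1 | intermediate
4 | 3,4-dihydroxybenzaldehyde | O=Cc1ccc(O)c(O)c1 | starting material
5 | 3,4-bis(tert-butyldimethylsilyloxy)benzaldehyde | O=Cc1ccc(O[Si](C)(C)C(C)(C)C)c(O[Si](C)(C)C(C)(C)C)c1 | intermediate
6 | [3,4-bis(tert-butyldimethylsilyloxy)phenyl]methanol | OCc1ccc(O[Si](C)(C)C(C)(C)C)c(O[Si](C)(C)C(C)(C)C)c1 | intermediate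
7 | 1-[2-{[3,4-bis(tert-butyldimethylsilyloxy)phenyl]methoxy}-6-hydroxy-4-(3-methylbut-2-enyloxy)phenyl]ethanone | CC(C)=CCOc1cc(O)c(C(C)=O)c(OCc2ccc(O[Si](C)(C)C(C)(C)C)c(O[Si](C)(C)C(C)(C)C)c2)c1 | intermediate
8 | 1-[2-{[3,4-bis(tert-butyldimethylsilyloxy)phenyl]methoxy}-4-(3-methylbut-2-enyloxy)-6-(triisopropylsilyloxy)phenyl]ethanone | CC(C)=CCOc1cc(O[Si](C(C)C)(C(C)C)C(C)C)c(C(C)=O)c(OCc2ccc(O[Si](C)(C)C(C)(C)C)c(O[Si](C)(C)C(C)(C)C)c2)c1 | intermediate
9 | lithium enolate of 8 (not isolated) | [Li+].C=C([O-])c1c(O[Si](C(C)C)(C(C)C)C(C)C)cc(OCC=C(C)C)cc1OCc1ccc(O[Si](C)(C)C(C)(C)C)c(O[Si](C)(C)C(C)(C)C)c1 | intermediate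
10 | 4,4,4-trifluoro-1-[2-{[3,4-bis(tert-butyldimethylsilyloxy)phenyl]methoxy}-4-(3-methylbut-2-enyloxy)-6-(triisopropylsilyloxy)phenyl]butane-1,3-dione (not isolated) | CC(C)=CCOc1cc(O[Si](C(C)C)(C(C)C)C(C)C)c(C(=O)CC(=O)C(F)(F)F)c(OCc2ccc(O[Si](C)(C)C(C)(C)C)c(O[Si](C)(C)C(C)(C)C)c2)c1 | intermediate
11 | 2-diazo-1-[2-{[3,4-bis(tert-butyldimethylsilyloxy)phenyl]methoxy}-4-(3-methylbut-2-enyloxy)-6-(triisopropylsilyloxy)phenyl]ethanone | CC(C)=CCOc1cc(O[Si](C(C)C)(C(C)C)C(C)C)c(C(=O)C=[N+]=[N-])c(OCc2ccc(O[Si](C)(C)C(C)(C)C)c(O[Si](C)(C)C(C)(C)C)c2)c1 | intermediate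
12 | (2S)-2-[3,4-bis(tert-butyldimethylsilyloxy)phenyl]-7-(3-methylbut-2-enyloxy)-5-(triisopropylsilyloxy)chroman-4-one | CC(C)=CCOc1cc(O[Si](C(C)C)(C(C)C)C(C)C)c2c(c1)O[C@H](c1ccc(O[Si](C)(C)C(C)(C)C)c(O[Si](C)(C)C(C)(C)C)c1)CC2=O | intermediate
13 | sodium enolate of 12 (not isolated) | [Na+].CC(C)=CCOc1cc(O[Si](C(C)C)(C(C)C)C(C)C)c2c(c1)O[C@H](c1ccc(O[Si](C)(C)C(C)(C)C)c(O[Si](C)(C)C(C)(C)C)c1)C=C2[O-] | intermediate
14 | (2R,3R)-2-[3,4-bis(tert-butyldimethylsilyloxy)phenyl]-3-hydroxy-7-(3-methylbut-2-enyloxy)-5-(triisopropylsilyloxy)chroman-4-one | CC(C)=CCOc1cc(O[Si](C(C)C)(C(C)C)C(C)C)c2c(c1)O[C@H](c1ccc(O[Si](C)(C)C(C)(C)C)c(O[Si](C)(C)C(C)(C)C)c1)[C@@H](O)C2=O | intermediate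
15 | (2R,3R)-2-(3,4-dihydroxyphenyl)-3,5-dihydroxy-7-(3-methylbut-2-enyloxy)chroman-4-one | CC(C)=CCOc1cc(O)c2c(c1)O[C@H](c1ccc(O)c(O)c1)[C@@H](O)C2=O | target

Total step count: 9. Longest linear sequence: 8 steps (4 to 15 through steps 2 to 9); from 1 the sequence is 7 steps.

Steps most likely to fail

Step 7. The carbene may be intercepted by the lone pair of O1 (five-membered oxonium ylide, then 1,2-shift of the electron-rich benzyl group), or the catalyst may discriminate the two enantiotopic benzylic hydrogens poorly. The fallback gives up the C–H insertion and builds flavanone 12 by enantioselective conjugate arylation of a chromone, a known route to 2-arylchroman-4-ones. It sets out from 3 and comes back to the route at 12.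
- Heating 3 with N,N-dimethylformamide dimethyl acetal in toluene should give the enaminone (E)-3-(dimethylamino)-1-[2,6-dihydroxy-4-(3-methylbut-2-enyloxy)phenyl]prop-2-en-1-one F1.
- Warming in AcOH should cyclise it, with loss of dimethylamine, to 5-hydroxy-7-(3-methylbut-2-enyloxy)chromen-4-one F2.
- TIPSOTf and 2,6-lutidine should convert this into 7-(3-methylbut-2-enyloxy)-5-(triisopropylsilyloxy)chromen-4-one F3.
- In parallel, commercial 4-bromocatechol is silylated (TBSCl, imidazole) to 4-bromo-1,2-bis(tert-butyldimethylsilyloxy)benzene F4, then taken through bromine–lithium exchange (n-BuLi, THF, −78 °C), B(OiPr)3 and mild aqueous work-up to [3,4-bis(tert-butyldimethylsilyloxy)phenyl]boronic acid F5.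
- Addition of F5 to F3 with Pd(OCOCF3)2 and the pyridine–oxazoline ligand t-BuPyOx (the antipode that gives the 2S product), NH4PF6, H2O, ClCH2CH2Cl, 60 °C should deliver 12, and the route continues at step 8.

Step 8. The enolate may undergo β-elimination with opening of ring C (loss of the C2 configuration through the chalcone), the neighbouring silyl group may migrate to the enolate oxygen, or oxygen may be delivered to the wrong face. The fallback replaces the free enolate by a Rubottom oxidation of a neutral enol silane. It sets out from 12 and comes back at 14.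
- TMSOTf and Et3N in CH2Cl2 at 0 °C should give the enol silane (2S)-2-[3,4-bis(tert-butyldimethylsilyloxy)phenyl]-7-(3-methylbut-2-enyloxy)-5-(triisopropylsilyloxy)-4-(trimethylsilyloxy)-2H-chromene F6.
- One equivalent of dimethyldioxirane in acetone/CH2Cl2 at −78 °C should oxidise it anti to the C2 aryl group, faster than the prenyl alkene, to (2R,3R)-2-[3,4-bis(tert-butyldimethylsilyloxy)phenyl]-7-(3-methylbut-2-enyloxy)-5-(triisopropylsilyloxy)-3-(trimethylsilyloxy)chroman-4-one F7.
- Citric acid in MeOH should remove the trimethylsilyl group to give 14.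

Step 4. The electron-rich benzylic oxyphosphonium may ionise and C-benzylate the phloroglucinol ring, or both ortho-phenols may be etherified. The fallback replaces the redox condensation by a Williamson alkylation of the phenoxide. It sets out from 6 and comes back at 7.
- Alcohol 6 is converted by the Appel reaction (CBr4, PPh3, CH2Cl2, 0 °C) into 4-(bromomethyl)-1,2-bis(tert-butyldimethylsilyloxy)benzene F8, used at once.
- F8 is combined with 3 and K2CO3 in dry acetone at rt; O-alkylation of the more reactive non-chelated phenoxide should give 7.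

Further compounds
F1 | step 7 | (E)-3-(dimethylamino)-1-[2,6-dihydroxy-4-(3-methylbut-2-enyloxy)phenyl]prop-2-en-1-one | CN(C)/C=C/C(=O)c1c(O)cc(OCC=C(C)C)cc1O
F2 | step 7 | 5-hydroxy-7-(3-methylbut-2-enyloxy)chromen-4-one | O=c1ccoc2cc(OCC=C(C)C)cc(O)c12
F3 | step 7 | 7-(3-methylbut-2-enyloxy)-5-(triisopropylsilyloxy)chromen-4-one | O=c1ccoc2cc(OCC=C(C)C)cc(O[Si](C(C)C)(C(C)C)C(C)C)c12
F4 | step 7 | 4-bromo-1,2-bis(tert-butyldimethylsilyloxy)benzene | Brc1ccc(O[Si](C)(C)C(C)(C)C)c(O[Si](C)(C)C(C)(C)C)c1
F5 | step 7 | [3,4-bis(tert-butyldimethylsilyloxy)phenyl]boronic acid | OB(O)c1ccc(O[Si](C)(C)C(C)(C)C)c(O[Si](C)(C)C(C)(C)C)c1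
F6 | step 8 | (2S)-2-[3,4-bis(tert-butyldimethylsilyloxy)phenyl]-7-(3-methylbut-2-enyloxy)-5-(triisopropylsilyloxy)-4-(trimethylsilyloxy)-2H-chromene | CC(C)=CCOc1cc(O[Si](C(C)C)(C(C)C)C(C)C)c2c(c1)O[C@H](c1ccc(O[Si](C)(C)C(C)(C)C)c(O[Si](C)(C)C(C)(C)C)c1)C=C2O[Si](C)(C)C
F7 | step 8 | (2R,3R)-2-[3,4-bis(tert-butyldimethylsilyloxy)phenyl]-7-(3-methylbut-2-enyloxy)-5-(triisopropylsilyloxy)-3-(trimethylsilyloxy)chroman-4-one | CC(C)=CCOc1cc(O[Si](C(C)C)(C(C)C)C(C)C)c2c(c1)O[C@H](c1ccc(O[Si](C)(C)C(C)(C)C)c(O[Si](C)(C)C(C)(C)C)c1)[C@@H](O[Si](C)(C)C)C2=O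
F8 | step 4 | 4-(bromomethyl)-1,2-bis(tert-butyldimethylsilyloxy)benzene | BrCc1ccc(O[Si](C)(C)C(C)(C)C)c(O[Si](C)(C)C(C)(C)C)c1
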